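Ring B of the target carries adjacent C2 and C3, each with a one-carbon branch (C9, C9'), next to the aryl-bearing C1. The C2–C3 bond is therefore disconnected by a [3,3] shift: C9 becomes a lactone carbonyl and C9' the inner alkene carbon of a (Z)-allylic ester, tied together in a ten-membered benzolactone that already holds the C1 diarylmethine. Ireland–Claisen rearrangement of its silyl ketene acetal forms C2–C3, contracts the macrocycle to ring B and sets C2 and C3 in one operation, leaving C9 as CO2H and C9' as vinyl. C1 comes from a rhodium-catalysed asymmetric arylation; reduction, alkene cleavage and debenzylation finish.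

Key step: step 8

Remark 1: atom labels follow the tetralin (C1–C4, C4a, C8a; C9 on C2, C9' on C3; ring A aromatic, ring B saturated); the target is (1R,2S,3R), with aryl trans to the C2 branch and the two CH2OH groups cis.
Remark 2: the macrolactone is planned with a (Z)-alkene, because a cis ketene acetal and a (Z)-alkene joined by a four-atom tether can overlap only in a boat, the geometry that gives the cis C2/C3 pair; this isomer should also cyclise more easily and can be made with defined geometry.
Remark 3: the enantiomer of the diene ligand in step 3 is the one that delivers aryl to the Si face of C3 of enoate 5; its sense of induction is to be confirmed on a small scale.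

Step 1
Reactants: 1 2-bromo-5-hydroxy-4-methoxybenzaldehyde; 2 benzyl bromide
Product: 3 5-(benzyloxy)-2-bromo-4-methoxybenzaldehyde
Conditions: K2CO3, DMF, 50 °C
Reagents that add atoms: benzyl bromide (2), BrCc1ccccc1
Why: Williamson ether synthesis: the phenoxide formed with K2CO3 displaces bromide from benzyl bromide (SN2), and the benzyl ether should withstand every later base, hydride and metal-catalysed step until the final hydrogenolysis.

Step 2
Reactants: 3 5-(benzyloxy)-2-bromo-4-methoxybenzaldehyde; 4 trimethyl phosphonoacetate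
Product: 5 methyl (2E)-3-[5-(benzyloxy)-2-bromo-4-methoxyphenyl]prop-2-enoate
Conditions: NaH, THF, 0 °C → rt
Reagents that add atoms: trimethyl phosphonoacetate (4), COC(=O)CP(=O)(OC)OC
Why: Horner–Wadsworth–Emmons olefination of the aryl aldehyde with the stabilised phosphonate anion should give the (E)-enoate, and it removes the aldehyde before any allylboron reagent (which adds to C=O groups) enters the route.

Step 3
Reactants: 5 methyl (2E)-3-[5-(benzyloxy)-2-bromo-4-methoxyphenyl]prop-2-enoate; 6 (4-benzyloxy-3-methoxyphenyl)boronic acid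
Product: 7 methyl (3R)-3-[5-(benzyloxy)-2-bromo-4-methoxyphenyl]-3-[4-(benzyloxy)-3-methoxyphenyl]propanoate
Conditions: [RhCl(C2H4)2]2 (2.5 mol %), 2,5-diphenylbicyclo[2.2.2]octa-2,5-diene (single enantiomer, 5.5 mol %), KOH (0.2 equiv), dioxane/H2O 10:1, 40 °C
Reagents that add atoms: (4-benzyloxy-3-methoxyphenyl)boronic acid (6), COc1cc(B(O)O)ccc1OCc1ccccc1
Why: Hayashi–Miyaura 1,4-addition: the aryl group passes from boron to the diene-bound rhodium centre, inserts across the enoate and the rhodium enolate is protonated by water, the C2-symmetric diene shielding one face so that aryl adds to the Si face of C3 and sets the (R)-diarylmethine (future C1), while the aryl bromide is left alone by this catalyst.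

Step 4
Reactants: 7 methyl (3R)-3-[5-(benzyloxy)-2-bromo-4-methoxyphenyl]-3-[4-(benzyloxy)-3-methoxyphenyl]propanoate; 8 allylboronic acid pinacol ester
Product: 9 methyl (3R)-3-[5-(benzyloxy)-4-methoxy-2-(prop-2-en-1-yl)phenyl]-3-[4-(benzyloxy)-3-methoxyphenyl]propanoate
Conditions: Pd(OAc)2 (5 mol %), SPhos (10 mol %), CsF, THF, 65 °C
Reagents that add atoms: allylboronic acid pinacol ester (8), C=CCB1OC(C)(C)C(C)(C)O1
Why: Suzuki–Miyaura coupling: zerovalent palladium (formed from Pd(OAc)2 and SPhos) inserts into the hindered, electron-rich C–Br bond, fluoride-assisted transfer of the unsubstituted allyl group and reductive elimination follow, and neither the ester nor the remote stereocentre is involved.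

Step 5
Reactants: 9 methyl (3R)-3-[5-(benzyloxy)-4-methoxy-2-(prop-2-en-1-yl)phenyl]-3-[4-(benzyloxy)-3-methoxyphenyl]propanoate; 10 (Z)-but-2-ene-1,4-diol
Product: 11 methyl (3R)-3-{5-(benzyloxy)-2-[(2Z)-4-hydroxybut-2-en-1-yl]-4-methoxyphenyl}-3-[4-(benzyloxy)-3-methoxyphenyl]propanoate
Conditions: Ru(=CH-C6H4-2-OiPr)(SIMes)(S2C6H2Cl2) (5 mol %; SIMes = 1,3-dimesitylimidazolidin-2-ylidene, S2C6H2Cl2 = 3,6-dichlorobenzene-1,2-dithiolate), 10 (3 equiv), THF, rt → 40 °C
Reagents that add atoms: (Z)-but-2-ene-1,4-diol (10), OC/C=C\CO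
Why: Stereoretentive olefin cross-metathesis: the dithiolate ruthenium carbene reacts through side-bound metallacyclobutanes that keep the substituents syn, so the CH–CH2OH unit of the (Z)-diol should be transferred to the terminal alkene with the (Z)-geometry retained, driven by the excess of diol.

Step 6
Reactants: 11 methyl (3R)-3-{5-(benzyloxy)-2-[(2Z)-4-hydroxybut-2-en-1-yl]-4-methoxyphenyl}-3-[4-(benzyloxy)-3-methoxyphenyl]propanoate
Product: 12 (3R)-3-{5-(benzyloxy)-2-[(2Z)-4-hydroxybut-2-en-1-yl]-4-methoxyphenyl}-3-[4-(benzyloxy)-3-methoxyphenyl]propanoic acid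
Conditions: LiOH·H2O, THF/MeOH/H2O, rt; then 1 M HCl to pH 3
Reagents that add atoms: lithium hydroxide, [Li+].[OH-]
Why: Saponification (BAc2 hydrolysis) of the unhindered methyl ester at room temperature should leave the benzyl ethers, the (Z)-allylic alcohol and the non-enolisable diarylmethine unchanged.

Step 7
Reactants: 12 (3R)-3-{5-(benzyloxy)-2-[(2Z)-4-hydroxybut-2-en-1-yl]-4-methoxyphenyl}-3-[4-(benzyloxy)-3-methoxyphenyl]propanoic acid
Product: 14 (1R,6Z)-11-(benzyloxy)-1-[4-(benzyloxy)-3-methoxyphenyl]-10-methoxy-1,2,5,8-tetrahydro-3H-4-benzoxecin-3-one, via mixed anhydride 13 (not isolated)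
Conditions: 2,4,6-Cl3C6H2COCl, Et3N, THF, rt; then slow addition to DMAP, toluene, 80 °C, final concentration about 1 mM
Reagents that add atoms: 2,4,6-trichlorobenzoyl chloride, O=C(Cl)c1c(Cl)cc(Cl)cc1Cl (its aroyl group is present in 13 only; none of its atoms remains in 14)
Why: Yamaguchi macrolactonisation: DMAP opens the mixed anhydride and the acylpyridinium is captured by the primary allylic hydroxyl under high dilution, the (Z)-alkene and the ortho-disubstituted ring A bending the seco acid so that ten-membered ring closure should outrun oligomerisation.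

Step 8
Reactants: 14 (1R,6Z)-11-(benzyloxy)-1-[4-(benzyloxy)-3-methoxyphenyl]-10-methoxy-1,2,5,8-tetrahydro-3H-4-benzoxecin-3-one
Product: 17 (1R,2R,3S)-7-(benzyloxy)-1-[4-(benzyloxy)-3-methoxyphenyl]-3-ethenyl-6-methoxy-1,2,3,4-tetrahydronaphthalene-2-carboxylic acid, via silyl ketene acetal 15 (not isolated), via trimethylsilyl ester 16 (not isolated)
Conditions: LiN(iPr)2, Me3SiCl/Et3N (premixed), THF, −78 °C → rt; then toluene, 80–110 °C; then 1 M HCl, THF, rt
Reagents that add atoms: chlorotrimethylsilane, C[Si](C)(C)Cl (its Me3Si group is carried by 15 and 16 only and is lost on work-up; 17 keeps no reagent atom)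
Why: LiN(iPr)2 removes a proton from C2 (the C1 methine and the C4 protons are far less acidic) and Me3SiCl traps the enolate as ketene acetal 15, whose C2=C9 bond must be cis within the ten-membered ring (C1 and the ring oxygen on the same side). On warming, a concerted suprafacial [3,3] shift joins C2 to C3 and breaks the allylic C–O bond to give silyl ester 16, which aqueous acid hydrolyses to 17; the closest known reaction type is the ester-enolate Claisen ring contraction of macrocyclic (Z)-allylic lactones to cis-2-vinylcycloalkanecarboxylic acids. Ring B closes transannularly: the four-atom tether C1–C8a–C4a–C4 already links both termini, so the ten-membered lactone contracts to the six-membered carbocycle as the new bond forms. Because the cis ketene acetal and the (Z)-alkene held by this short tether can overlap only in a boat, C9 and C9' are eclipsed across the forming bond, which sets C3 with vinyl cis to carboxyl. The configuration of C2 relative to C1 is set by allylic 1,3-strain: the C1–H bond lies near the plane of the ketene acetal beside the ring oxygen, the C1 aryl takes the outward pseudo-equatorial position of the forming ring, and C3 bonds to the face of C2 that leaves carboxyl trans to aryl. The step needs this facial selectivity and chemoselective α-deprotonation: the preset C1 centre supplies the first, and silylation in situ at −78 °C the second by suppressing self-condensation and base-induced 1,4-elimination of the allylic carboxylate.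

Step 9
Reactants: 17 (1R,2R,3S)-7-(benzyloxy)-1-[4-(benzyloxy)-3-methoxyphenyl]-3-ethenyl-6-methoxy-1,2,3,4-tetrahydronaphthalene-2-carboxylic acid
Product: 18 [(1R,2R,3S)-7-(benzyloxy)-1-[4-(benzyloxy)-3-methoxyphenyl]-3-ethenyl-6-methoxy-1,2,3,4-tetrahydronaphthalen-2-yl]methanol
Conditions: LiAlH4, THF, 0 → 40 °C; H2O/NaOH work-up
Reagents that add atoms: none
Why: Hydride reduction: LiAlH4 converts the carboxylate into the primary alkoxide without enolisation, so C2 should keep its configuration, and it does not touch the vinyl group or the benzyl ethers.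

Step 10
Reactants: 18 [(1R,2R,3S)-7-(benzyloxy)-1-[4-(benzyloxy)-3-methoxyphenyl]-3-ethenyl-6-methoxy-1,2,3,4-tetrahydronaphthalen-2-yl]methanol
Product: 21 [(1R,2S,3R)-7-(benzyloxy)-1-[4-(benzyloxy)-3-methoxyphenyl]-6-methoxy-1,2,3,4-tetrahydronaphthalene-2,3-diyl]dimethanol, via triol 19 (not isolated), via hydroxy aldehyde 20 (not isolated)
Conditions: K2OsO4·2H2O (2 mol %), NaIO4, 2,6-lutidine, dioxane/H2O 3:1, rt; extraction, crude 20 in MeOH, NaBH4, 0 °C
Reagents that add atoms: sodium periodate, [Na+].[O-]I(=O)(=O)=O, and water, O (oxygen source for the new C9'–O bond, passed on by the osmium catalyst)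
Why: Lemieux–Johnson cleavage followed by borohydride reduction: catalytic dihydroxylation of the terminal alkene and periodate cleavage give the C9' aldehyde, which the neighbouring C9 hydroxyl holds as a cis-fused lactol (this and the buffered medium guard C3 against epimerisation) until NaBH4 reduces it, and the sequence spares the electron-rich rings and benzyl ethers that ozone could attack.

Step 11
Reactants: 21 [(1R,2S,3R)-7-(benzyloxy)-1-[4-(benzyloxy)-3-methoxyphenyl]-6-methoxy-1,2,3,4-tetrahydronaphthalene-2,3-diyl]dimethanol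
Product: 22 [(1R,2S,3R)-7-hydroxy-1-(4-hydroxy-3-methoxyphenyl)-6-methoxy-1,2,3,4-tetrahydronaphthalene-2,3-diyl]dimethanol (target)
Conditions: H2 (1 atm), Pd/C (10 wt %), EtOAc/MeOH, rt
Reagents that add atoms: none
Why: Catalytic hydrogenolysis cleaves both benzylic C–O bonds of the aryl benzyl ethers on palladium under neutral conditions, while the alcohols, methyl ethers and the three stereocentres are inert.

Compound list
1 | 2-bromo-5-hydroxy-4-methoxybenzaldehyde | COc1cc(Br)c(C=O)cc1O | starting material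
2 | benzyl bromide | BrCc1ccccc1 | starting material
3 | 5-(benzyloxy)-2-bromo-4-methoxybenzaldehyde | COc1cc(Br)c(C=O)cc1OCc1ccccc1 | intermediate
4 | trimethyl phosphonoacetate | COC(=O)CP(=O)(OC)OC | starting material
5 | methyl (2E)-3-[5-(benzyloxy)-2-bromo-4-methoxyphenyl]prop-2-enoate | COC(=O)/C=C/c1cc(OCc2ccccc2)c(OC)cc1Br | intermediate
6 | (4-benzyloxy-3-methoxyphenyl)boronic acid | COc1cc(B(O)O)ccc1OCc1ccccc1 | starting material
7 | methyl (3R)-3-[5-(benzyloxy)-2-bromo-4-methoxyphenyl]-3-[4-(benzyloxy)-3-methoxyphenyl]propanoate | COC(=O)C[C@H](c1ccc(OCc2ccccc2)c(OC)c1)c1cc(OCc2ccccc2)c(OC)cc1Br | intermediate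
8 | allylboronic acid pinacol ester | C=CCB1OC(C)(C)C(C)(C)O1 | starting material
9 | methyl (3R)-3-[5-(benzyloxy)-4-methoxy-2-(prop-2-en-1-yl)phenyl]-3-[4-(benzyloxy)-3-methoxyphenyl]propanoate | COC(=O)C[C@H](c1ccc(OCc2ccccc2)c(OC)c1)c1cc(OCc2ccccc2)c(OC)cc1CC=C | intermediate
10 | (Z)-but-2-ene-1,4-diol | OC/C=C\CO | starting material
11 | methyl (3R)-3-{5-(benzyloxy)-2-[(2Z)-4-hydroxybut-2-en-1-yl]-4-methoxyphenyl}-3-[4-(benzyloxy)-3-methoxyphenyl]propanoate | COC(=O)C[C@H](c1ccc(OCc2ccccc2)c(OC)c1)c1cc(OCc2ccccc2)c(OC)cc1C/C=C\CO | intermediate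
12 | (3R)-3-{5-(benzyloxy)-2-[(2Z)-4-hydroxybut-2-en-1-yl]-4-methoxyphenyl}-3-[4-(benzyloxy)-3-methoxyphenyl]propanoic acid | OC(=O)C[C@H](c1ccc(OCc2ccccc2)c(OC)c1)c1cc(OCc2ccccc2)c(OC)cc1C/C=C\CO | intermediate
13 | mixed anhydride of acid 12 with 2,4,6-trichlorobenzoic acid | O=C(OC(=O)c1c(Cl)cc(Cl)cc1Cl)C[C@H](c1ccc(OCc2ccccc2)c(OC)c1)c1cc(OCc2ccccc2)c(OC)cc1C/C=C\CO | intermediate
14 | (1R,6Z)-11-(benzyloxy)-1-[4-(benzyloxy)-3-methoxyphenyl]-10-methoxy-1,2,5,8-tetrahydro-3H-4-benzoxecin-3-one (ten-membered benzo-fused (Z)-allylic lactone; ring atoms C9(=O), C2, C1, C8a, C4a, C4, C3, C9', OCH2, O) | O=C1C[C@H](c2ccc(OCc3ccccc3)c(OC)c2)c2cc(OCc3ccccc3)c(OC)cc2C/C=C\CO1 | intermediate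
15 | trimethylsilyl ketene acetal of 14 (C2=C9 bond with C1 cis to the ring oxygen and Me3SiO trans to C1; (Z)-alkene kept) | C[Si](C)(C)O/C1=C/[C@H](c2ccc(OCc3ccccc3)c(OC)c2)c2cc(OCc3ccccc3)c(OC)cc2C/C=C\CO1 | intermediate
16 | trimethylsilyl (1R,2R,3S)-7-(benzyloxy)-1-[4-(benzyloxy)-3-methoxyphenyl]-3-ethenyl-6-methoxy-1,2,3,4-tetrahydronaphthalene-2-carboxylate | COc1cc([C@@H]2c3cc(OCc4ccccc4)c(OC)cc3C[C@@H](C=C)[C@H]2C(=O)O[Si](C)(C)C)ccc1OCc1ccccc1 | intermediate
17 | (1R,2R,3S)-7-(benzyloxy)-1-[4-(benzyloxy)-3-methoxyphenyl]-3-ethenyl-6-methoxy-1,2,3,4-tetrahydronaphthalene-2-carboxylic acid (aryl trans to carboxyl, carboxyl cis to vinyl) | COc1cc([C@@H]2c3cc(OCc4ccccc4)c(OC)cc3C[C@@H](C=C)[C@H]2C(=O)O)ccc1OCc1ccccc1 | intermediate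
18 | [(1R,2R,3S)-7-(benzyloxy)-1-[4-(benzyloxy)-3-methoxyphenyl]-3-ethenyl-6-methoxy-1,2,3,4-tetrahydronaphthalen-2-yl]methanol | COc1cc([C@@H]2c3cc(OCc4ccccc4)c(OC)cc3C[C@@H](C=C)[C@H]2CO)ccc1OCc1ccccc1 | intermediate
19 | triol: 18 with the vinyl group dihydroxylated to CH(OH)CH2OH on C3 (both carbinol epimers) | COc1cc([C@@H]2c3cc(OCc4ccccc4)c(OC)cc3C[C@@H](C(O)CO)[C@H]2CO)ccc1OCc1ccccc1 | intermediate
20 | hydroxy aldehyde: 21 with C9' as CHO on C3, cis to the C2 CH2OH group (open form; equilibrates with its cis-fused lactol) | COc1cc([C@@H]2c3cc(OCc4ccccc4)c(OC)cc3C[C@@H](C=O)[C@H]2CO)ccc1OCc1ccccc1 | intermediate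
21 | [(1R,2S,3R)-7-(benzyloxy)-1-[4-(benzyloxy)-3-methoxyphenyl]-6-methoxy-1,2,3,4-tetrahydronaphthalene-2,3-diyl]dimethanol | COc1cc([C@@H]2c3cc(OCc4ccccc4)c(OC)cc3C[C@@H](CO)[C@H]2CO)ccc1OCc1ccccc1 | intermediate
22 | [(1R,2S,3R)-7-hydroxy-1-(4-hydroxy-3-methoxyphenyl)-6-methoxy-1,2,3,4-tetrahydronaphthalene-2,3-diyl]dimethanol | COc1cc([C@@H]2c3cc(O)c(OC)cc3C[C@@H](CO)[C@H]2CO)ccc1O | target

Total step count: 11
Longest linear sequence: 11 steps (1 → 22)

Steps most likely to fail

Step 8. The C1 centre may discriminate poorly between the two faces of the ketene acetal in the boat, or the strained boat may be reached so slowly that the enolate or ketene acetal is lost by 1,4-elimination of the allylic carboxylate. The fallback closes ring B stepwise and sets C3 under thermodynamic control; it sets out from 11 and comes back at 21. Hydroxy ester 11 is converted (MsCl, Et3N; then LiCl, DMF) into the (Z)-allylic chloride F1. LiN(SiMe3)2 in THF (−78 → 0 °C) then closes ring B by intramolecular SN2' alkylation of the ester enolate (six-membered ring, exo mode); after equilibration of C2 with NaOMe/MeOH this should give mainly the all-trans vinyl ester F2. LiAlH4 gives the primary alcohol F3, and K2OsO4·2H2O/NaIO4/2,6-lutidine cleavage of the vinyl group gives the trans-fused lactol F4. Ag2CO3 on Celite (toluene, reflux) oxidises F4 to the trans-fused lactone F5, with the carbonyl at C9' and the OCH2 at C9. NaOMe in MeOH (acidic work-up) then epimerises C3, the carbon α to the lactone carbonyl, to the more stable cis-fused lactone F6. This trans-to-cis preference is known for 1-aryltetralin γ-lactones of this type, so either C3 epimer from the cyclisation should converge. LiAlH4 reduces F6 to diol 21.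

Step 7. Intermolecular esterification (diolide and oligomer formation) may outrun closure of the strained ten-membered ring. The fallback closes the same ring at the alkene instead of the ester; it sets out from 9 and comes back at 14, and it also bypasses step 5. Ester 9 is saponified (LiOH, THF/MeOH/H2O) to the acid F7, which is esterified with allyl alcohol (EDC·HCl, DMAP, CH2Cl2) to the allyl ester F8. Ring-closing metathesis with the second-generation Hoveyda–Grubbs catalyst (toluene, 80 °C, about 1 mM, ethene purged) joins C3 and C9' to give lactone 14. Ring strain in the benzo-fused ten-membered ring is expected to favour the (Z)-alkene.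

Step 5. The catalyst may decompose before full conversion, the allyl double bond may migrate into conjugation with ring A, or the (Z)-geometry may be partly lost. The fallback uses thermodynamic metathesis and the chair pathway of the rearrangement; it sets out from 9 and comes back at 16 (and so at 17). Cross-metathesis of 9 with 10 and the second-generation Hoveyda–Grubbs catalyst (CH2Cl2, 40 °C) should give the (E)-allylic alcohol F9. LiOH gives the (E)-hydroxy acid F10, and the Yamaguchi conditions of step 7, via the mixed anhydride F11, give the (E)-lactone F12. LiN(iPr)2/Me3SiCl gives the ketene acetal F13, in which a cis ketene acetal and an (E)-alkene can overlap only in a chair. In that chair the C4 tether is pseudo-equatorial at C3 and the C1 tether pseudo-axial at C2, which again places C9 and C9' cis, so the shift is expected to give the same silyl ester 16 and, after hydrolysis, acid 17.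

Further compounds
F1 | step 8 | methyl (3R)-3-{5-(benzyloxy)-2-[(2Z)-4-chlorobut-2-en-1-yl]-4-methoxyphenyl}-3-[4-(benzyloxy)-3-methoxyphenyl]propanoate | COC(=O)C[C@H](c1ccc(OCc2ccccc2)c(OC)c1)c1cc(OCc2ccccc2)c(OC)cc1C/C=C\CCl
F2 | step 8 | methyl (1R,2R,3R)-7-(benzyloxy)-1-[4-(benzyloxy)-3-methoxyphenyl]-3-ethenyl-6-methoxy-1,2,3,4-tetrahydronaphthalene-2-carboxylate (all-trans) | COc1cc([C@@H]2c3cc(OCc4ccccc4)c(OC)cc3C[C@H](C=C)[C@H]2C(=O)OC)ccc1OCc1ccccc1
F3 | step 8 | [(1R,2R,3R)-7-(benzyloxy)-1-[4-(benzyloxy)-3-methoxyphenyl]-3-ethenyl-6-methoxy-1,2,3,4-tetrahydronaphthalen-2-yl]methanol | COc1cc([C@@H]2c3cc(OCc4ccccc4)c(OC)cc3C[C@H](C=C)[C@H]2CO)ccc1OCc1ccccc1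
F4 | step 8 | trans-fused lactol (C9'H(OH)–O–C9H2 bridging C3 and C2, aryl trans to the C2 branch, anomeric mixture) | COc1cc([C@@H]2c3cc(OCc4ccccc4)c(OC)cc3C[C@@H]3C(O)OC[C@@H]23)ccc1OCc1ccccc1
F5 | step 8 | trans-fused γ-lactone (C9'(=O)–O–C9H2, carbonyl on C3, aryl trans to the C2 branch) | COc1cc([C@@H]2c3cc(OCc4ccccc4)c(OC)cc3C[C@@H]3C(=O)OC[C@@H]23)ccc1OCc1ccccc1
F6 | step 8 | cis-fused γ-lactone (C3 epimer of F5; aryl trans to the C2 branch) | COc1cc([C@@H]2c3cc(OCc4ccccc4)c(OC)cc3C[C@H]3C(=O)OC[C@@H]23)ccc1OCc1ccccc1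
F7 | step 7 | (3R)-3-[5-(benzyloxy)-4-methoxy-2-(prop-2-en-1-yl)phenyl]-3-[4-(benzyloxy)-3-methoxyphenyl]propanoic acid | OC(=O)C[C@H](c1ccc(OCc2ccccc2)c(OC)c1)c1cc(OCc2ccccc2)c(OC)cc1CC=C
F8 | step 7 | prop-2-en-1-yl (3R)-3-[5-(benzyloxy)-4-methoxy-2-(prop-2-en-1-yl)phenyl]-3-[4-(benzyloxy)-3-methoxyphenyl]propanoate | C=CCOC(=O)C[C@H](c1ccc(OCc2ccccc2)c(OC)c1)c1cc(OCc2ccccc2)c(OC)cc1CC=C
F9 | step 5 | methyl (3R)-3-{5-(benzyloxy)-2-[(2E)-4-hydroxybut-2-en-1-yl]-4-methoxyphenyl}-3-[4-(benzyloxy)-3-methoxyphenyl]propanoate | COC(=O)C[C@H](c1ccc(OCc2ccccc2)c(OC)c1)c1cc(OCc2ccccc2)c(OC)cc1C/C=C/CO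
F10 | step 5 | (3R)-3-{5-(benzyloxy)-2-[(2E)-4-hydroxybut-2-en-1-yl]-4-methoxyphenyl}-3-[4-(benzyloxy)-3-methoxyphenyl]propanoic acid | OC(=O)C[C@H](c1ccc(OCc2ccccc2)c(OC)c1)c1cc(OCc2ccccc2)c(OC)cc1C/C=C/CO
F11 | step 5 | mixed anhydride of acid F10 with 2,4,6-trichlorobenzoic acid | O=C(OC(=O)c1c(Cl)cc(Cl)cc1Cl)C[C@H](c1ccc(OCc2ccccc2)c(OC)c1)c1cc(OCc2ccccc2)c(OC)cc1C/C=C/CO
F12 | step 5 | (1R,6E)-11-(benzyloxy)-1-[4-(benzyloxy)-3-methoxyphenyl]-10-methoxy-1,2,5,8-tetrahydro-3H-4-benzoxecin-3-one | O=C1C[C@H](c2ccc(OCc3ccccc3)c(OC)c2)c2cc(OCc3ccccc3)c(OC)cc2C/C=C/CO1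
F13 | step 5 | trimethylsilyl ketene acetal of F12 (C1 cis to the ring oxygen, (E)-alkene kept) | C[Si](C)(C)O/C1=C/[C@H](c2ccc(OCc3ccccc3)c(OC)c2)c2cc(OCc3ccccc3)c(OC)cc2C/C=C/CO1
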